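Grey and violet are one charge read at two times, so I need what that charge holds at each time.

| setting | south-west | north-east | south | grey | violet |
|---|---|---|---|---|---|
| starting material | 1 M | 1 M | 0.50 M | 1.0 M | 1.0 M |
| free catalyst | 11 mM | 44 mM | 22 mM | 22 mM | 22 mM |
| remark | run made earlier | run made earlier | run made earlier |  |  |
| time |  |  |  | 4.0 min | 2.5 min |

- which of the two ends with the higher amount of target, in percent of the starting material charged ("neither" if they lie within 2 percentage points) (grey / violet / neither)
- target at the end, in percent of the starting material charged, grey
- target at the end, in percent of the starting material charged, violet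



| run | time / min | target / % |
|---|---|---|
| south-west | 0.167 | 1 |
| south-west | 0.333 | 2 |
| south-west | 0.667 | 5 |
| south-west | 1.00 | 8 |
| south-west | 1.33 | 8 |
| south-west | 2.00 | 10 |
| south-west | 2.50 | 13 |
| north-east | 0.167 | 3 |
| north-east | 0.333 | 6 |
| north-east | 0.667 | 13 |
| north-east | 1.00 | 16 |
| north-east | 1.33 | 17 |
| north-east | 2.00 | 28 |
| north-east | 2.50 | 30 |
| south | 0.200 | 5 |
| south | 0.667 | 13 |
| south | 1.00 | 19 |
| south | 1.50 | 27 |
| south | 2.50 | 38 |

(standard deviation of a reading: 1.5 percentage points)

I read the south-west column against the north-east one. Their starting material is the same and their catalyst differs by a factor of 4.00. At 2.50 min they stand at 13% and 30%, a ratio of 2.31. From this I take the doubling gain, the factor by which target at a fixed time grows when the catalyst charge doubles with the starting material held: the square root of that ratio, 1.52, a reading with scatter. It is smaller than the 2 of plain proportion.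

Violet has twice the south-west catalyst, so I scale the south-west reading of 13% by the gain and expect 19.7%.

Now the lower rows. Grey runs 1.50 min past violet, as long as the stretch from 1.00 min to 2.50 min, over which the south-west column climbs from 8% to 13%. Scaled by the gain, and assuming that pace holds, this adds 7.6 percentage points, which is more than the margin of 2 points. My grey is 27.3%.

The forecast says grey, with 28% for grey and 20.5% for violet: “Grey is higher simply because it runs longer.” My two figures lie 0.70 points and 0.80 points under its figures.

The flask gives grey, with 28.5% for grey and 20.0% for violet.

    starting material + free catalyst → catalyst intermediate (k = 4.20 /M/s)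
    catalyst intermediate → free catalyst + target (k = 0.110 /s)
    2 catalyst intermediate ⇌ resting dimer (K = 99.0 /M, k = 0.390 /M/s)
    2 free catalyst → spent catalyst (k = 0.150 /M/s)

In violet at 0.853 min, catalyst intermediate has a half-life of 0.11 min by releasing target, while starting material has 7.5 min by meeting free catalyst. At 2.50 min, violet's catalyst stands as 57.8% resting dimer, its resting state, 40.7% catalyst intermediate, 1.37% free catalyst and 0.109% spent catalyst, and 78% of the starting material is left. Grey's figure has moved by 5 points at 0.848 M of starting material, or at 3.11 min with the amounts held. Divided by the gain, grey's 28.5% gives 18.8% for the south-west flask at 4.0 min, which holds 18.0%.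

The runs stem from a simulated flask with made-up constants; scatter was added.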